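**Strategy.** Jezonodione is a bicyclo[3.2.1]oct-3-ene-2,8-dione whose cyclopentanone ring C1–C7–C6–C5–C8 holds a non-enolisable 1,3-diketone (C2, C8) around bridgehead C1. C1 is treated as an inserted carbon. An all-trans 2,3-diaryl-4-alkylcyclobutanone (C8, C7, C6, C5), made by an auxiliary-controlled keteniminium–styrene [2+2] cycloaddition, carries on C5 a chain ending in a diazomethyl ketone (C2, C1). A Lewis acid makes the diazo carbon add to the cyclobutanone carbonyl, and the benzylic carbon C7 then migrates from C8 to C1 with loss of N2. This one operation closes the six-membered ring, expands the four-membered ring to the cyclopentanone and fixes both bridgeheads. Dehydrogenation and demethylation finish the route.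

Key step: step 7

Assumption: the (2S,5S)-2,5-dimethylpyrrolidine auxiliary is taken to shield the keteniminium face that leads to the (3S)-cyclobutanone; if the sense of induction is the opposite, the (2R,5R)-amine is used and nothing else changes.

Step 1
Reactants: 1 (3,4-dimethoxyphenyl)acetyl chloride; 2 (2S,5S)-2,5-dimethylpyrrolidine
Product: 3 2-(3,4-dimethoxyphenyl)-1-[(2S,5S)-2,5-dimethylpyrrolidin-1-yl]ethan-1-one
Conditions: Et3N, CH2Cl2, 0 °C to rt
Reagents that add atoms: none
Why: N-acylation of the secondary amine by the acid chloride (amide formation) installs the C2-symmetric auxiliary; no stereocentre is formed.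

Step 2
Reactants: 3 amide; 4 1-ethenyl-3,5-dimethoxybenzene
Product: 7 (2S,3S)-2-(3,4-dimethoxyphenyl)-3-(3,5-dimethoxyphenyl)cyclobutan-1-one, via keteniminium triflate 5 (not isolated), via cyclobutaniminium triflate 6 (not isolated)
Conditions: Tf2O, 2,4,6-collidine, ClCH2CH2Cl, −20 to 60 °C; then aq. NaHCO3, rt
Reagents that add atoms: water, O
Why: Ghosez keteniminium–alkene [2+2] cycloaddition, in which the iminium carbon bonds to the styrene CH2 and the benzylic cation closes on the enamine carbon; the C2-symmetric pyrrolidine blocks one face and so sets C3, and the epimerisable benzylic C2 settles trans to the C3 aryl during the bicarbonate hydrolysis.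

Step 3
Reactants: 7 cyclobutanone; 8 (E)-3-(3,4-dimethoxyphenyl)prop-2-enal
Product: 11 (2S,3S,4E)-2-(3,4-dimethoxyphenyl)-3-(3,5-dimethoxyphenyl)-4-[(E)-3-(3,4-dimethoxyphenyl)prop-2-en-1-ylidene]cyclobutan-1-one, via lithium aldolate 9 (not isolated), via aldol mesylate 10 (not isolated)
Conditions: LiN(SiMe3)2, THF, −78 °C; 8, −78 to −20 °C; MsCl; then DBU, 0 °C to rt
Reagents that add atoms: none
Why: Aldol condensation in which the bulky amide deprotonates the unhindered CH2 (C4), the lithium enolate adds 1,2 to the enal, and only this aldol (not one formed at the aryl-bearing C2) can lose mesylate by E1cB to give the conjugated (E)-alkylidene ketone; C3 is untouched.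

Step 4
Reactants: 11 alkylidenecyclobutanone; 12 tert-butyl[(1-methoxyethenyl)oxy]dimethylsilane
Product: 14 methyl (4E)-3-[(1S,2S,3S)-3-(3,4-dimethoxyphenyl)-2-(3,5-dimethoxyphenyl)-4-oxocyclobutyl]-5-(3,4-dimethoxyphenyl)pent-4-enoate (both C3 epimers of the chain), via silyl enol ether 13 (not isolated)
Conditions: TBSOTf (10 mol %), CH2Cl2, −78 °C; then 1 M HCl, THF, 0 °C; then Et3N (cat.), CH2Cl2, rt
Reagents that add atoms: none
Why: Mukaiyama–Michael 1,4-addition of the ketene silyl acetal to the exocyclic enone carbon (1,4 keeps the styrene conjugation that 1,6 would destroy); hydrolysis and amine equilibration of the two enolisable ring carbons should give the all-trans cyclobutanone under thermodynamic control, and the new side-chain stereocentre is erased in step 8.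

Step 5
Reactants: 14 methyl ester
Product: 15 (4E)-3-[(1S,2S,3S)-3-(3,4-dimethoxyphenyl)-2-(3,5-dimethoxyphenyl)-4-oxocyclobutyl]-5-(3,4-dimethoxyphenyl)pent-4-enoic acid
Conditions: Me3SnOH, ClCH2CH2Cl, 70 °C; then 1 M HCl
Reagents that add atoms: trimethyltin hydroxide, C[Sn](C)(C)O
Why: Tin hydroxide ester cleavage under near-neutral conditions, chosen so that the base-sensitive alpha-aryl cyclobutanone is not opened; no stereocentre is affected.

Step 6
Reactants: 15 carboxylic acid
Product: 17 (5E)-1-diazo-4-[(1S,2S,3S)-3-(3,4-dimethoxyphenyl)-2-(3,5-dimethoxyphenyl)-4-oxocyclobutyl]-6-(3,4-dimethoxyphenyl)hex-5-en-2-one, via acid chloride 16 (not isolated)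
Conditions: (COCl)2, DMF (cat.), CH2Cl2, 0 °C; then Me3SiCHN2, MeCN/THF, 0 °C
Reagents that add atoms: (trimethylsilyl)diazomethane, C[Si](C)(C)C=[N+]=[N-]
Why: First stage of an Arndt–Eistert sequence (C-acylation of the silyl diazomethane by the acid chloride, chloride then removes silicon); without a Lewis acid this reagent should leave the cyclobutanone untouched.

Step 7
Reactants: 17 diazoketone
Product: 19 (1S,5S,6R,7R)-7-(3,4-dimethoxyphenyl)-6-(3,5-dimethoxyphenyl)-4-[(E)-2-(3,4-dimethoxyphenyl)ethenyl]bicyclo[3.2.1]octane-2,8-dione (both C4 epimers), via diazonium betaine 18 (not isolated)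
Conditions: BF3·OEt2, CH2Cl2, −78 to 0 °C
Reagents that add atoms: none
Why: BF3 activates the cyclobutanone carbonyl C8, the diazo carbon C1 adds to it in a 6-exo-trig closure on the face that carries the C5 chain (cis-fused bicyclo[4.2.0] betaine 18), and the C8–C7 bond, antiperiplanar to the departing N2, shifts to C1, so that the four-membered ring C8–C7–C6–C5 becomes the cyclopentanone C8–C1–C7–C6–C5. The closest known reactions are the BF3-promoted ring expansion of cyclobutanones with diazo carbonyl compounds (Tiffeneau–Demjanov-type homologation) and the intramolecular diazoalkyl–ketone ring enlargements that give bridged bicyclic ketones. C7 migrates with retention and C5 and C6 are untouched, so the all-trans cyclobutanone is translated into the 7-endo and 6-exo aryl groups, while C1 can only take the bridged configuration. The step needs migration of C7 and not of the ring carbon C5 (which would give a cis-bicyclo[3.3.0]octanedione) and no closure to an oxirane: C7 is benzylic and electron-rich, lies outside the new six-membered ring and can align with a pseudo-axial C–N2 bond, and the boron-bound oxygen is a poor nucleophile. Addition should be reversible for both C1 epimers, so the betaine that can shift C7 drains the equilibrium.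

Step 8
Reactants: 19 saturated diketone
Product: 21 (1S,5R,6R,7R)-7-(3,4-dimethoxyphenyl)-6-(3,5-dimethoxyphenyl)-4-[(E)-2-(3,4-dimethoxyphenyl)ethenyl]bicyclo[3.2.1]oct-3-ene-2,8-dione, via trimethylsilyl enol ether 20 (not isolated)
Conditions: LiN(SiMe3)2, Me3SiCl, THF, −78 °C; then Pd(OAc)2, MeCN, rt
Reagents that add atoms: none
Why: Saegusa–Ito dehydrogenation: only C3 can be enolised because the other alpha positions (C1, C5) are bridgeheads, and beta-hydride loss from C4 gives the C3=C4 enone conjugated with the styryl group and removes the C4 stereocentre.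

Step 9
Reactants: 21 hexamethyl ether
Product: 22 jezonodione, (1S,5R,6R,7R)-7-(3,4-dihydroxyphenyl)-6-(3,5-dihydroxyphenyl)-4-[(E)-2-(3,4-dihydroxyphenyl)ethenyl]bicyclo[3.2.1]oct-3-ene-2,8-dione
Conditions: BBr3, CH2Cl2, −78 to 0 °C; then ice-water
Reagents that add atoms: none
Why: Lewis acid cleavage of the six aryl methyl ethers (the usual last step for oligostilbenes) with an acidic, non-nucleophilic work-up that should spare the non-enolisable 1,3-diketone; no stereocentre is touched.

**Compound list** (CIP descriptors are derived from the SMILES, which are definitive)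

1 | (3,4-dimethoxyphenyl)acetyl chloride | COc1ccc(CC(=O)Cl)cc1OC | starting material
2 | (2S,5S)-2,5-dimethylpyrrolidine | C[C@H]1CC[C@H](C)N1 | starting material
3 | 2-(3,4-dimethoxyphenyl)-1-[(2S,5S)-2,5-dimethylpyrrolidin-1-yl]ethan-1-one | COc1ccc(CC(=O)N2[C@@H](C)CC[C@@H]2C)cc1OC | intermediate
4 | 1-ethenyl-3,5-dimethoxybenzene (3,5-dimethoxystyrene) | C=Cc1cc(OC)cc(OC)c1 | starting material
5 | keteniminium triflate from 3 (not isolated) | COc1ccc(C=C=[N+]2[C@@H](C)CC[C@@H]2C)cc1OC.[O-]S(=O)(=O)C(F)(F)F | intermediate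
6 | cyclobutaniminium triflate, 2,3-trans isomer shown (not isolated) | C1(=[N+]2[C@@H](C)CC[C@@H]2C)C[C@H](c2cc(OC)cc(OC)c2)[C@H]1c1ccc(OC)c(OC)c1.[O-]S(=O)(=O)C(F)(F)F | intermediate
7 | (2S,3S)-2-(3,4-dimethoxyphenyl)-3-(3,5-dimethoxyphenyl)cyclobutan-1-one (trans) | O=C1C[C@H](c2cc(OC)cc(OC)c2)[C@H]1c1ccc(OC)c(OC)c1 | intermediate
8 | (E)-3-(3,4-dimethoxyphenyl)prop-2-enal | COc1ccc(/C=C/C=O)cc1OC | starting material
9 | lithium aldolate at C4 of 7, carbinol epimers (not isolated) | O=C1[C@@H](C([O-])/C=C/c2ccc(OC)c(OC)c2)[C@H](c2cc(OC)cc(OC)c2)[C@H]1c1ccc(OC)c(OC)c1.[Li+] | intermediate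
10 | aldol mesylate (not isolated) | O=C1[C@@H](C(OS(C)(=O)=O)/C=C/c2ccc(OC)c(OC)c2)[C@H](c2cc(OC)cc(OC)c2)[C@H]1c1ccc(OC)c(OC)c1 | intermediate
11 | (2S,3S,4E)-2-(3,4-dimethoxyphenyl)-3-(3,5-dimethoxyphenyl)-4-[(E)-3-(3,4-dimethoxyphenyl)prop-2-en-1-ylidene]cyclobutan-1-one | O=C1/C(=C/C=C/c2ccc(OC)c(OC)c2)[C@H](c2cc(OC)cc(OC)c2)[C@H]1c1ccc(OC)c(OC)c1 | intermediate
12 | tert-butyl[(1-methoxyethenyl)oxy]dimethylsilane | C=C(OC)O[Si](C)(C)C(C)(C)C | starting material
13 | tert-butyldimethylsilyl enol ether (1-silyloxycyclobutene) of 14 (not isolated) | CC(C)(C)[Si](C)(C)OC1=C(C(CC(=O)OC)/C=C/c2ccc(OC)c(OC)c2)[C@H](c2cc(OC)cc(OC)c2)[C@H]1c1ccc(OC)c(OC)c1 | intermediate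
14 | methyl (4E)-3-[(1S,2S,3S)-3-(3,4-dimethoxyphenyl)-2-(3,5-dimethoxyphenyl)-4-oxocyclobutyl]-5-(3,4-dimethoxyphenyl)pent-4-enoate, all-trans ring, chain C3 epimers | O=C1[C@@H](C(CC(=O)OC)/C=C/c2ccc(OC)c(OC)c2)[C@H](c2cc(OC)cc(OC)c2)[C@H]1c1ccc(OC)c(OC)c1 | intermediate
15 | corresponding pent-4-enoic acid | O=C1[C@@H](C(CC(=O)O)/C=C/c2ccc(OC)c(OC)c2)[C@H](c2cc(OC)cc(OC)c2)[C@H]1c1ccc(OC)c(OC)c1 | intermediate
16 | corresponding acid chloride (not isolated) | O=C1[C@@H](C(CC(=O)Cl)/C=C/c2ccc(OC)c(OC)c2)[C@H](c2cc(OC)cc(OC)c2)[C@H]1c1ccc(OC)c(OC)c1 | intermediate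
17 | (5E)-1-diazo-4-[(1S,2S,3S)-3-(3,4-dimethoxyphenyl)-2-(3,5-dimethoxyphenyl)-4-oxocyclobutyl]-6-(3,4-dimethoxyphenyl)hex-5-en-2-one | O=C1[C@@H](C(CC(=O)C=[N+]=[N-])/C=C/c2ccc(OC)c(OC)c2)[C@H](c2cc(OC)cc(OC)c2)[C@H]1c1ccc(OC)c(OC)c1 | intermediate
18 | boron-bound diazonium betaine: cis-fused 2-diazonio-3-oxobicyclo[4.2.0]octan-1-olate BF3 adduct with 5-styryl, 7-(3,5-dimethoxyphenyl) and 8-(3,4-dimethoxyphenyl) groups (not isolated) | F[B-](F)(F)O[C@]12C([N+]#N)C(=O)CC(/C=C/c3ccc(OC)c(OC)c3)[C@H]1[C@H](c1cc(OC)cc(OC)c1)[C@H]2c1ccc(OC)c(OC)c1 | intermediate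
19 | (1S,5S,6R,7R)-7-(3,4-dimethoxyphenyl)-6-(3,5-dimethoxyphenyl)-4-[(E)-2-(3,4-dimethoxyphenyl)ethenyl]bicyclo[3.2.1]octane-2,8-dione, C4 epimers | O=C1CC(/C=C/c2ccc(OC)c(OC)c2)[C@@H]2C(=O)[C@H]1[C@H](c1ccc(OC)c(OC)c1)[C@H]2c1cc(OC)cc(OC)c1 | intermediate
20 | 2-(trimethylsilyloxy)bicyclo[3.2.1]oct-2-en-8-one from 19, stereocentres as in 19 (not isolated) | C[Si](C)(C)OC1=CC(/C=C/c2ccc(OC)c(OC)c2)[C@@H]2C(=O)[C@H]1[C@H](c1ccc(OC)c(OC)c1)[C@H]2c1cc(OC)cc(OC)c1 | intermediate
21 | (1S,5R,6R,7R)-7-(3,4-dimethoxyphenyl)-6-(3,5-dimethoxyphenyl)-4-[(E)-2-(3,4-dimethoxyphenyl)ethenyl]bicyclo[3.2.1]oct-3-ene-2,8-dione | O=C1C=C(/C=C/c2ccc(OC)c(OC)c2)[C@@H]2C(=O)[C@H]1[C@H](c1ccc(OC)c(OC)c1)[C@H]2c1cc(OC)cc(OC)c1 | intermediate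
22 | jezonodione, (1S,5R,6R,7R)-7-(3,4-dihydroxyphenyl)-6-(3,5-dihydroxyphenyl)-4-[(E)-2-(3,4-dihydroxyphenyl)ethenyl]bicyclo[3.2.1]oct-3-ene-2,8-dione | O=C1C=C(/C=C/c2ccc(O)c(O)c2)[C@@H]2C(=O)[C@H]1[C@H](c1ccc(O)c(O)c1)[C@H]2c1cc(O)cc(O)c1 | target

**Total step count:** 9. **Longest linear sequence:** 9 steps (1 to 22).

**Steps most likely to fail**

Step 7. The betaine may shift the wrong bond (the ring carbon C5 instead of the benzylic C7, leading to a fused diquinane), close to an oxirane, or the diazoketone may decompose under the Lewis acid before it adds. The fallback separates bond formation from migration and changes the migrating species from a diazonium betaine to a rhodium carbenoid. It sets out from 17: DBU in MeCN at 0 °C should effect the intramolecular aldol-type addition of the diazo carbon to the cyclobutanone to give the cis-fused 2-diazo-1-hydroxybicyclo[4.2.0]octan-3-one F1. Rh2(OAc)4 (2 mol %) in CH2Cl2 should then give the carbenoid, whose vacant orbital overlaps with the exocyclic, pseudo-axial C–C bond to C7 and hardly with the ring bond to C5, so that the 1,2-shift delivers the 1,3-diketone. Both are known reaction types for beta-hydroxy-alpha-diazo carbonyl compounds. The fallback returns to the route at 19.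

Step 2. The keteniminium ion may attack the electron-rich dimethoxyarene of 4 (Friedel–Crafts) in competition with the alkene, and the auxiliary may give insufficient facial selectivity. The fallback builds the ring with a neutral ketene and sets the configuration by deprotonation; it costs three more steps. It sets out from 4: dichloroketene (Cl3CCOCl, Zn–Cu couple, Et2O) should give 2,2-dichloro-3-(3,5-dimethoxyphenyl)cyclobutan-1-one F2. Zn in AcOH then gives the achiral 3-(3,5-dimethoxyphenyl)cyclobutan-1-one F3. Enantioselective deprotonation with C2-symmetric lithium bis(1-phenylethyl)amide, LiN(CHMePh)2 (the enantiomer that the drawn configuration requires), and Me3SiCl in THF at −100 °C gives the (S)-silyl enol ether F4. Arylation of F4 with (3,4-dimethoxyphenyl)(mesityl)iodonium triflate and Cu(OTf)2 (10 mol %), followed by Et3N equilibration to the trans isomer, returns to the route at 7.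

Step 9. Boron tribromide may cleave the strained, non-enolisable 1,3-diketone (bromide addition and retro-Claisen fragmentation) or add HBr across the dienone while six ethers are being removed. The fallback moves the demethylation ahead of the dehydrogenation and ends with a fluoride deprotection. It sets out from 19: BBr3 gives the saturated hexaphenol F5, and TBSCl with imidazole in DMF gives the hexakis(tert-butyldimethylsilyl) ether F6. The Saegusa–Ito sequence of step 8 (LiN(SiMe3)2, Me3SiCl; Pd(OAc)2) then gives the silylated enone F7, and HF·pyridine in THF at 0 °C returns to the route at 22.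

**Further compounds**

F1 | step 7 | cis-fused 2-diazo-1-hydroxy-8-(3,4-dimethoxyphenyl)-7-(3,5-dimethoxyphenyl)-5-[(E)-2-(3,4-dimethoxyphenyl)ethenyl]bicyclo[4.2.0]octan-3-one | O[C@]12C(=[N+]=[N-])C(=O)CC(/C=C/c3ccc(OC)c(OC)c3)[C@H]1[C@H](c1cc(OC)cc(OC)c1)[C@H]2c1ccc(OC)c(OC)c1
F2 | step 2 | 2,2-dichloro-3-(3,5-dimethoxyphenyl)cyclobutan-1-one (racemic) | O=C1CC(c2cc(OC)cc(OC)c2)C1(Cl)Cl
F3 | step 2 | 3-(3,5-dimethoxyphenyl)cyclobutan-1-one | O=C1CC(c2cc(OC)cc(OC)c2)C1
F4 | step 2 | {[(3S)-3-(3,5-dimethoxyphenyl)cyclobut-1-en-1-yl]oxy}trimethylsilane | C[Si](C)(C)OC1=C[C@@H](c2cc(OC)cc(OC)c2)C1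
F5 | step 9 | (1S,5S,6R,7R)-7-(3,4-dihydroxyphenyl)-6-(3,5-dihydroxyphenyl)-4-[(E)-2-(3,4-dihydroxyphenyl)ethenyl]bicyclo[3.2.1]octane-2,8-dione, C4 epimers | O=C1CC(/C=C/c2ccc(O)c(O)c2)[C@@H]2C(=O)[C@H]1[C@H](c1ccc(O)c(O)c1)[C@H]2c1cc(O)cc(O)c1
F6 | step 9 | hexakis(tert-butyldimethylsilyl) ether of F5 | O=C1CC(/C=C/c2ccc(O[Si](C)(C)C(C)(C)C)c(O[Si](C)(C)C(C)(C)C)c2)[C@@H]2C(=O)[C@H]1[C@H](c1ccc(O[Si](C)(C)C(C)(C)C)c(O[Si](C)(C)C(C)(C)C)c1)[C@H]2c1cc(O[Si](C)(C)C(C)(C)C)cc(O[Si](C)(C)C(C)(C)C)c1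
F7 | step 9 | hexakis(tert-butyldimethylsilyl) ether of jezonodione | O=C1C=C(/C=C/c2ccc(O[Si](C)(C)C(C)(C)C)c(O[Si](C)(C)C(C)(C)C)c2)[C@@H]2C(=O)[C@H]1[C@H](c1ccc(O[Si](C)(C)C(C)(C)C)c(O[Si](C)(C)C(C)(C)C)c1)[C@H]2c1cc(O[Si](C)(C)C(C)(C)C)cc(O[Si](C)(C)C(C)(C)C)c1
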